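**Retrosynthetic overview**

1. Target 25 comes from dithiane 23 by unveiling the C1 ketone and E1cB loss of a C3 mesylate (C2=C3); 23 comes from the spiro-dithiane 20 by functional-group changes only.
2. 20 comes from bis-epoxide 13 and silyl dithiane 16 by a [5+1] anion-relay annulation that forms C1–C2 and C1–C6; the only ring, the carbocycle C1–C6, is closed in this one step.
3. Feature used: in the carbocycle C1–C6 the C1 carbonyl lies between C2 and C6, and each of these adjoins an oxygen-bearing carbon (C5–OH, and C3–O once C2=C3 is read as a dehydrated β-hydroxy ketone). This is the pattern left when one acyl dianion equivalent opens two oxiranes.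
4. 13 comes from dienol 8 (oleyl alcohol plus one carbon, α-methylenation, vinyl Grignard). Hydroxyl-directed epoxidation of a 2-substituted secondary allylic alcohol is erythro-selective, which would lead to a cis C4/C5 diol, whereas the target's trans diol needs the threo epoxy alcohol. C5 is therefore set by Sharpless epoxidation/kinetic resolution, C4 is then inverted by Mitsunobu reaction, and the second oxirane is added by a matched Sharpless epoxidation.

Key step: step 11

Assumption: ring atoms keep the numbering of the target in all precursors (C1 carbonyl, C2=C3, C4 secondary carbinol, C5 tertiary carbinol bearing the chain, C6 methylene); oleyl alcohol is taken as the pure (Z)-isomer; the C3 configuration of 12–24 is defined but irrelevant to the target because C3 becomes sp2.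

**Step 1**
Reactants: 1 oleyl alcohol, (9Z)-octadec-9-en-1-ol
Product: 2 (9Z)-1-bromooctadec-9-ene
Conditions: CBr4, PPh3, CH2Cl2, 0 °C → rt
Reagents that add atoms: carbon tetrabromide, BrC(Br)(Br)Br
Why: Appel reaction, in which bromide displaces the oxyphosphonium of the primary alcohol (SN2) under neutral conditions that leave the Z-alkene untouched.

**Step 2**
Reactants: 2 (9Z)-1-bromooctadec-9-ene
Product: 5 (10Z)-nonadec-10-enal, via (9Z)-octadec-9-en-1-ylmagnesium bromide 3 (not isolated), via bromomagnesium hemiaminalate 4 (not isolated)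
Conditions: Mg, THF, reflux; DMF, 0 °C; 1 M HCl
Reagents that add atoms: N,N-dimethylformamide, CN(C)C=O
Why: Bouveault aldehyde synthesis, in which the Grignard reagent adds once to DMF and the tetrahedral adduct survives until acidic work-up, so the chain grows by exactly one carbon (the future C4).

**Step 3**
Reactants: 5 (10Z)-nonadec-10-enal
Product: 6 (10Z)-2-methylidenenonadec-10-enal
Conditions: 37% aq CH2O, pyrrolidine (10 mol %), EtCO2H (10 mol %), i-PrOH, 45 °C
Reagents that add atoms: formaldehyde, C=O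
Why: amine-catalysed Mannich condensation with formaldehyde followed by loss of the amine (organocatalytic α-methylenation of an aldehyde) installs the methylene carbon that becomes C6.

**Step 4**
Reactants: 6 (10Z)-2-methylidenenonadec-10-enal; 7 vinylmagnesium bromide
Product: 8 rac-(12Z)-4-methylidenehenicosa-1,12-dien-3-ol
Conditions: THF, −78 → 0 °C; sat. aq NH4Cl
Reagents that add atoms: none
Why: 1,2-addition of a vinyl Grignard reagent to the 2-substituted acrolein at low temperature gives the racemic bis-allylic alcohol, whose carbinol carbon (future C4) is resolved in step 5.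

**Step 5**
Reactants: 8 rac-(12Z)-4-methylidenehenicosa-1,12-dien-3-ol
Product: 9 (1R)-1-[(2S)-2-[(8Z)-heptadec-8-en-1-yl]oxiran-2-yl]prop-2-en-1-ol (erythro)
Conditions: Ti(OiPr)4 (0.15 equiv), D-(−)-DIPT (0.20 equiv), t-BuOOH (0.45 equiv), 4 Å MS, CH2Cl2, −20 °C
Reagents that add atoms: tert-butyl hydroperoxide, CC(C)(C)OO
Why: Katsuki–Sharpless epoxidation run as a kinetic resolution, in which D-(−)-DIPT matches the (R)-alcohol and delivers oxygen to its electron-richer 1,1-disubstituted alkene from the face that makes the oxirane carbon (future C5) S and erythro to the carbinol, while the monosubstituted vinyl group reacts far more slowly, the (S)-alcohol is left behind, and the remote Z-alkene, lacking a directing hydroxyl, is not touched.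

**Step 6**
Reactants: 9 (1R)-1-[(2S)-2-[(8Z)-heptadec-8-en-1-yl]oxiran-2-yl]prop-2-en-1-ol
Product: 10 (1S)-1-[(2S)-2-[(8Z)-heptadec-8-en-1-yl]oxiran-2-yl]prop-2-en-1-yl 4-nitrobenzoate
Conditions: 4-O2NC6H4CO2H, PPh3, DIAD, toluene, 0 °C → rt
Reagents that add atoms: 4-nitrobenzoic acid, O=C(O)c1ccc(cc1)[N+](=O)[O-]
Why: Mitsunobu esterification with inversion (SN2 of the carboxylate on the alkoxyphosphonium) turns the erythro into the threo relationship required for the trans C4/C5 diol, C4 becoming S, with the acidic 4-nitrobenzoic acid chosen for the hindered carbinol and the electron-poor oxirane neighbour disfavouring ionisation.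

**Step 7**
Reactants: 10 (1S)-1-[(2S)-2-[(8Z)-heptadec-8-en-1-yl]oxiran-2-yl]prop-2-en-1-yl 4-nitrobenzoate
Product: 11 (1S)-1-[(2S)-2-[(8Z)-heptadec-8-en-1-yl]oxiran-2-yl]prop-2-en-1-ol (threo)
Conditions: K2CO3 (cat.), MeOH, 0 °C
Reagents that add atoms: none
Why: base-catalysed transesterification of the activated 4-nitrobenzoate is fast at 0 °C, so the alkoxide is present too briefly for Payne rearrangement onto the fully substituted oxirane carbon.

**Step 8**
Reactants: 11 (1S)-1-[(2S)-2-[(8Z)-heptadec-8-en-1-yl]oxiran-2-yl]prop-2-en-1-ol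
Product: 12 (S)-[(2S)-2-[(8Z)-heptadec-8-en-1-yl]oxiran-2-yl][(2S)-oxiran-2-yl]methanol
Conditions: Ti(OiPr)4 (1.0 equiv), D-(−)-DIPT (1.2 equiv), t-BuOOH (2 equiv), 4 Å MS, CH2Cl2, −20 °C, several days
Reagents that add atoms: tert-butyl hydroperoxide, CC(C)(C)OO
Why: hydroxyl-directed Katsuki–Sharpless epoxidation of the remaining vinyl group in the matched sense (D-(−)-DIPT with the (S)-carbinol) should give the erythro (S)-oxirane at C3 as one diastereomer, a control that only serves homogeneity since C3 becomes sp2 later, and the need for a directing hydroxyl again protects the chain alkene.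

**Step 9**
Reactants: 12 (S)-[(2S)-2-[(8Z)-heptadec-8-en-1-yl]oxiran-2-yl][(2S)-oxiran-2-yl]methanol
Product: 13 (2S)-2-[(8Z)-heptadec-8-en-1-yl]-2-[(S)-(methoxymethoxy)[(2S)-oxiran-2-yl]methyl]oxirane
Conditions: MOMCl, i-Pr2NEt, CH2Cl2, 0 °C → rt
Reagents that add atoms: chloromethyl methyl ether, COCCl
Why: O-alkylation with MOMCl under amine base (no free alkoxide, no Lewis acid) caps the C4 hydroxyl without Payne rearrangement or oxirane opening.

**Step 10**
Reactants: 14 1,3-dithiane
Product: 16 2-(tert-butyldimethylsilyl)-1,3-dithiane, via 2-lithio-1,3-dithiane 15 (not isolated)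
Conditions: n-BuLi, THF, −30 °C; TBSCl, −78 °C → rt
Reagents that add atoms: tert-butyldimethylsilyl chloride, CC(C)(C)[Si](C)(C)Cl
Why: Corey–Seebach lithiation of 1,3-dithiane and C-silylation give the linchpin that carries C1 as a masked carbonyl.

**Step 11**
Reactants: 16 2-(tert-butyldimethylsilyl)-1,3-dithiane; 13 (2S)-2-[(8Z)-heptadec-8-en-1-yl]-2-[(S)-(methoxymethoxy)[(2S)-oxiran-2-yl]methyl]oxirane
Product: 20 (8S,9S,10S)-10-[(tert-butyldimethylsilyl)oxy]-8-[(8Z)-heptadec-8-en-1-yl]-9-(methoxymethoxy)-1,5-dithiaspiro[5.5]undecan-8-ol, via 2-lithio-2-(tert-butyldimethylsilyl)-1,3-dithiane 17 (not isolated), via C3 lithium alkoxide 18 (not isolated), via silyl-shifted 2-lithiodithiane 19 (not isolated)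
Conditions: 16, t-BuLi, Et2O, −78 → −45 °C; 13, −78 → −25 °C; HMPA, −78 °C → rt; aq NH4Cl
Reagents that add atoms: none
Why: The lithiated silyl dithiane 17 opens the monosubstituted oxirane of 13 at its CH2 (C2) by SN2 in ether, where the C3 lithium alkoxide 18 is stable; adding HMPA triggers a 1,4-Brook shift of silicon from C1 to the C3 oxygen and regenerates the dithiane carbanion 19, which attacks the CH2 (C6) of the 2,2-disubstituted oxirane intramolecularly. The closest known reaction type is the solvent-controlled anion-relay coupling of 2-silyl-1,3-dithianes with two epoxides, including its use on bis-epoxides to close carbocycles. The carbocycle C1–C6 closes in the 6-endo mode with respect to the oxirane, because the alternative 5-exo site C5 is fully substituted and closed to SN2. No stereocentre is created: C1 is a spiro carbon with two identical sulfur arms, and C3, C4 and C5 keep their C–O bonds, so the threo C4/C5 pair of 13 becomes the trans C4–O/C5–O pair of 20. The step needs site order (C2 before C6, since a first attack at C6 would leave a closure onto the monosubstituted oxirane in which 5-exo attack at C3 competes), and this is secured by the lower hindrance of a CH2 next to a CH compared with the neopentyl-type CH2 next to quaternary C5 and by running the first opening cold without HMPA.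

**Step 12**
Reactants: 20 (8S,9S,10S)-10-[(tert-butyldimethylsilyl)oxy]-8-[(8Z)-heptadec-8-en-1-yl]-9-(methoxymethoxy)-1,5-dithiaspiro[5.5]undecan-8-ol
Product: 21 (8S,9S,10S)-8-[(8Z)-heptadec-8-en-1-yl]-9-(methoxymethoxy)-1,5-dithiaspiro[5.5]undecane-8,10-diol
Conditions: TBAF, THF, 0 °C → rt
Reagents that add atoms: none
Why: fluoride-mediated cleavage of the secondary silyl ether, to which the dithiane, the MOM acetal, the tertiary alcohol and the alkene are inert.

**Step 13**
Reactants: 21 (8S,9S,10S)-8-[(8Z)-heptadec-8-en-1-yl]-9-(methoxymethoxy)-1,5-dithiaspiro[5.5]undecane-8,10-diol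
Product: 22 (8S,9S,10S)-8-[(8Z)-heptadec-8-en-1-yl]-8-hydroxy-9-(methoxymethoxy)-1,5-dithiaspiro[5.5]undecan-10-yl methanesulfonate
Conditions: MsCl, pyridine, DMAP (cat.), CH2Cl2, 0 °C
Reagents that add atoms: methanesulfonyl chloride, CS(=O)(=O)Cl
Why: sulfonylation in pyridine proceeds by direct attack on the sulfonyl chloride and is sterically selective for the secondary C3 hydroxyl over the tertiary C5 hydroxyl, while C4 is still capped as the MOM ether.

**Step 14**
Reactants: 22 (8S,9S,10S)-8-[(8Z)-heptadec-8-en-1-yl]-8-hydroxy-9-(methoxymethoxy)-1,5-dithiaspiro[5.5]undecan-10-yl methanesulfonate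
Product: 23 (8S,9S,10S)-8-[(8Z)-heptadec-8-en-1-yl]-8,9-dihydroxy-1,5-dithiaspiro[5.5]undecan-10-yl methanesulfonate
Conditions: HCl (conc., cat.), MeOH, 40 °C
Reagents that add atoms: none
Why: acid-catalysed transacetalisation to methanol removes the MOM group at a stage where the dithiane, the mesylate and the tertiary alcohol (not yet β to a carbonyl) tolerate acid, so the sensitive hydroxy enone never meets acid.

**Step 15**
Reactants: 23 (8S,9S,10S)-8-[(8Z)-heptadec-8-en-1-yl]-8,9-dihydroxy-1,5-dithiaspiro[5.5]undecan-10-yl methanesulfonate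
Product: 25 (4S,5S)-5-[(8Z)-heptadec-8-en-1-yl]-4,5-dihydroxycyclohex-2-en-1-one, via β-mesyloxy ketone 24 (not isolated)
Conditions: MeI, CaCO3, MeCN–H2O (9:1), 35 °C; then Et3N, CH2Cl2, 0 °C
Reagents that add atoms: water, O
Why: alkylative hydrolysis of the dithiane (S-methylation, thionium hydrolysis) under carbonate buffer unveils the C1 ketone, and the β-mesyloxy ketone then undergoes E1cB elimination with a mild amine base to place C2=C3 in conjugation, leaving C4 and C5 untouched.

**Compound list**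

1 | oleyl alcohol, (9Z)-octadec-9-en-1-ol | CCCCCCCC/C=C\CCCCCCCCO | starting material
2 | (9Z)-1-bromooctadec-9-ene | CCCCCCCC/C=C\CCCCCCCCBr | intermediate
3 | (9Z)-octadec-9-en-1-ylmagnesium bromide | CCCCCCCC/C=C\CCCCCCCC[Mg]Br | intermediate
4 | bromomagnesium (10Z)-1-(dimethylamino)nonadec-10-en-1-olate (hemiaminalate) | CCCCCCCC/C=C\CCCCCCCCC(O[Mg]Br)N(C)C | intermediate
5 | (10Z)-nonadec-10-enal | CCCCCCCC/C=C\CCCCCCCCC=O | intermediate
6 | (10Z)-2-methylidenenonadec-10-enal | CCCCCCCC/C=C\CCCCCCCC(=C)C=O | intermediate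
7 | vinylmagnesium bromide | C=C[Mg]Br | starting material
8 | rac-(12Z)-4-methylidenehenicosa-1,12-dien-3-ol | CCCCCCCC/C=C\CCCCCCCC(=C)C(O)C=C | intermediate
9 | (1R)-1-[(2S)-2-[(8Z)-heptadec-8-en-1-yl]oxiran-2-yl]prop-2-en-1-ol | CCCCCCCC/C=C\CCCCCCC[C@]1(CO1)[C@H](O)C=C | intermediate
10 | (1S)-1-[(2S)-2-[(8Z)-heptadec-8-en-1-yl]oxiran-2-yl]prop-2-en-1-yl 4-nitrobenzoate | CCCCCCCC/C=C\CCCCCCC[C@]1(CO1)[C@@H](OC(=O)c2ccc(cc2)[N+](=O)[O-])C=C | intermediate
11 | (1S)-1-[(2S)-2-[(8Z)-heptadec-8-en-1-yl]oxiran-2-yl]prop-2-en-1-ol | CCCCCCCC/C=C\CCCCCCC[C@]1(CO1)[C@@H](O)C=C | intermediate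
12 | (S)-[(2S)-2-[(8Z)-heptadec-8-en-1-yl]oxiran-2-yl][(2S)-oxiran-2-yl]methanol | CCCCCCCC/C=C\CCCCCCC[C@]1(CO1)[C@@H](O)[C@@H]1CO1 | intermediate
13 | (2S)-2-[(8Z)-heptadec-8-en-1-yl]-2-[(S)-(methoxymethoxy)[(2S)-oxiran-2-yl]methyl]oxirane | CCCCCCCC/C=C\CCCCCCC[C@]1(CO1)[C@@H](OCOC)[C@@H]1CO1 | intermediate
14 | 1,3-dithiane | C1CSCSC1 | starting material
15 | 2-lithio-1,3-dithiane | [Li]C1SCCCS1 | intermediate
16 | 2-(tert-butyldimethylsilyl)-1,3-dithiane | CC(C)(C)[Si](C)(C)C1SCCCS1 | intermediate
17 | 2-lithio-2-(tert-butyldimethylsilyl)-1,3-dithiane | CC(C)(C)[Si](C)(C)C1([Li])SCCCS1 | intermediate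
18 | lithium (2S,3S)-1-[2-(tert-butyldimethylsilyl)-1,3-dithian-2-yl]-3-[(2S)-2-[(8Z)-heptadec-8-en-1-yl]oxiran-2-yl]-3-(methoxymethoxy)propan-2-olate | CCCCCCCC/C=C\CCCCCCC[C@]1(CO1)[C@@H](OCOC)[C@@H](O[Li])CC2(SCCCS2)[Si](C)(C)C(C)(C)C | intermediate
19 | [2-[(2S,3S)-2-[(tert-butyldimethylsilyl)oxy]-3-[(2S)-2-[(8Z)-heptadec-8-en-1-yl]oxiran-2-yl]-3-(methoxymethoxy)propyl]-1,3-dithian-2-yl]lithium | CCCCCCCC/C=C\CCCCCCC[C@]1(CO1)[C@@H](OCOC)[C@@H](O[Si](C)(C)C(C)(C)C)CC2([Li])SCCCS2 | intermediate
20 | (8S,9S,10S)-10-[(tert-butyldimethylsilyl)oxy]-8-[(8Z)-heptadec-8-en-1-yl]-9-(methoxymethoxy)-1,5-dithiaspiro[5.5]undecan-8-ol | CCCCCCCC/C=C\CCCCCCC[C@]1(O)CC2(SCCCS2)C[C@H](O[Si](C)(C)C(C)(C)C)[C@@H]1OCOC | intermediate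
21 | (8S,9S,10S)-8-[(8Z)-heptadec-8-en-1-yl]-9-(methoxymethoxy)-1,5-dithiaspiro[5.5]undecane-8,10-diol | CCCCCCCC/C=C\CCCCCCC[C@]1(O)CC2(SCCCS2)C[C@H](O)[C@@H]1OCOC | intermediate
22 | (8S,9S,10S)-8-[(8Z)-heptadec-8-en-1-yl]-8-hydroxy-9-(methoxymethoxy)-1,5-dithiaspiro[5.5]undecan-10-yl methanesulfonate | CCCCCCCC/C=C\CCCCCCC[C@]1(O)CC2(SCCCS2)C[C@H](OS(C)(=O)=O)[C@@H]1OCOC | intermediate
23 | (8S,9S,10S)-8-[(8Z)-heptadec-8-en-1-yl]-8,9-dihydroxy-1,5-dithiaspiro[5.5]undecan-10-yl methanesulfonate | CCCCCCCC/C=C\CCCCCCC[C@]1(O)CC2(SCCCS2)C[C@H](OS(C)(=O)=O)[C@@H]1O | intermediate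
24 | (1S,2S,3S)-3-[(8Z)-heptadec-8-en-1-yl]-2,3-dihydroxy-5-oxocyclohexyl methanesulfonate | CCCCCCCC/C=C\CCCCCCC[C@]1(O)CC(=O)C[C@H](OS(C)(=O)=O)[C@@H]1O | intermediate
25 | (4S,5S)-5-[(8Z)-heptadec-8-en-1-yl]-4,5-dihydroxycyclohex-2-en-1-one | CCCCCCCC/C=C\CCCCCCC[C@]1(O)CC(=O)C=C[C@@H]1O | target

**Step count**

Total steps: 15. Longest linear sequence: 14 steps (steps 1–9 and 11–15); step 10 is a one-step branch.

**Steps most likely to fail**

Step 11. The relay may not stay intramolecular: the carbanion released by the silyl shift, or unconsumed 17, may open an oxirane of a second molecule and give oligomers. Alternatively the first opening may occur at C6, after which closure onto the monosubstituted oxirane can take the 5-exo course. The fallback sets out from 13 and returns to the route at 20; it makes the two C–C bonds in separate, isolable operations without a silyl shift. 2-Lithio-1,3-dithiane 15 (from 14, n-BuLi, THF, −30 °C) opens the monosubstituted oxirane of 13 (THF, −30 → 0 °C; aq NH4Cl) to give (2S,3S)-1-(1,3-dithian-2-yl)-3-[(2S)-2-[(8Z)-heptadec-8-en-1-yl]oxiran-2-yl]-3-(methoxymethoxy)propan-2-ol F1, which can be purified free of any C6-opened isomer. Silylation (TBSCl, imidazole, DMF, rt) gives 2-[(2S,3S)-2-[(tert-butyldimethylsilyl)oxy]-3-[(2S)-2-[(8Z)-heptadec-8-en-1-yl]oxiran-2-yl]-3-(methoxymethoxy)propyl]-1,3-dithiane F2. Deprotonation of the dithiane C–H (n-BuLi, THF–HMPA, −78 → 0 °C, high dilution) and intramolecular opening of the 2,2-disubstituted oxirane at C6 should then give 20.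

Step 6. The alkoxyphosphonium of the hindered allylic carbinol may be displaced slowly or with allylic transposition (SN2′), or the acid may open the oxirane, so that inversion at C4 is not clean. The fallback sets out from 6 and returns at 11; it creates C4 by carbonyl addition to an epoxy aldehyde of fixed C5 configuration, so no inversion is needed. Luche reduction of 6 (NaBH4, CeCl3·7H2O, MeOH, 0 °C) gives (10Z)-2-methylidenenonadec-10-en-1-ol F3. Katsuki–Sharpless epoxidation (Ti(OiPr)4, D-(−)-DIPT, t-BuOOH, 4 Å MS, CH2Cl2, −20 °C) gives [(2R)-2-[(8Z)-heptadec-8-en-1-yl]oxiran-2-yl]methanol F4, with C5 fixed by the catalyst. Parikh–Doering oxidation (SO3·pyridine, DMSO, i-Pr2NEt, CH2Cl2, 0 °C) gives the non-enolisable (2S)-2-[(8Z)-heptadec-8-en-1-yl]oxirane-2-carbaldehyde F5. Addition of 7 (THF, −78 °C) is expected to follow the Felkin–Anh course (attack anti to the oxirane C–O bond, past the tied-back ring CH2 and away from the chain) and to favour the threo alcohol 11; its erythro epimer is 9 and is removed by chromatography.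

Step 15. Once the ketone is free, the unprotected hydroxy enone may suffer base-induced isomerisation of the γ-hydroxy enone to a 1,4-diketone, retro-aldol cleavage of C5–C6, or dehydration towards the aromatic hydroquinone during the elimination. The fallback sets out from 22 (step 14 is omitted) and returns at 25; it runs the basic step with C4 still protected and removes the acetal last under cold, non-basic conditions. 22 is treated with MeI and CaCO3 in MeCN–H2O and then with Et3N to give, via (1S,2S,3S)-3-[(8Z)-heptadec-8-en-1-yl]-3-hydroxy-2-(methoxymethoxy)-5-oxocyclohexyl methanesulfonate F6 (not isolated), (4S,5S)-5-[(8Z)-heptadec-8-en-1-yl]-5-hydroxy-4-(methoxymethoxy)cyclohex-2-en-1-one F7. Me2BBr (CH2Cl2, −78 °C; NaHCO3 work-up) then cleaves the MOM acetal to give 25.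

**Further compounds**

F1 | step 11 | (2S,3S)-1-(1,3-dithian-2-yl)-3-[(2S)-2-[(8Z)-heptadec-8-en-1-yl]oxiran-2-yl]-3-(methoxymethoxy)propan-2-ol | CCCCCCCC/C=C\CCCCCCC[C@]1(CO1)[C@@H](OCOC)[C@@H](O)CC2SCCCS2
F2 | step 11 | 2-[(2S,3S)-2-[(tert-butyldimethylsilyl)oxy]-3-[(2S)-2-[(8Z)-heptadec-8-en-1-yl]oxiran-2-yl]-3-(methoxymethoxy)propyl]-1,3-dithiane | CCCCCCCC/C=C\CCCCCCC[C@]1(CO1)[C@@H](OCOC)[C@@H](O[Si](C)(C)C(C)(C)C)CC2SCCCS2
F3 | step 6 | (10Z)-2-methylidenenonadec-10-en-1-ol | CCCCCCCC/C=C\CCCCCCCC(=C)CO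
F4 | step 6 | [(2R)-2-[(8Z)-heptadec-8-en-1-yl]oxiran-2-yl]methanol | CCCCCCCC/C=C\CCCCCCC[C@]1(CO1)CO
F5 | step 6 | (2S)-2-[(8Z)-heptadec-8-en-1-yl]oxirane-2-carbaldehyde | CCCCCCCC/C=C\CCCCCCC[C@]1(CO1)C=O
F6 | step 15 | (1S,2S,3S)-3-[(8Z)-heptadec-8-en-1-yl]-3-hydroxy-2-(methoxymethoxy)-5-oxocyclohexyl methanesulfonate | CCCCCCCC/C=C\CCCCCCC[C@]1(O)CC(=O)C[C@H](OS(C)(=O)=O)[C@@H]1OCOC
F7 | step 15 | (4S,5S)-5-[(8Z)-heptadec-8-en-1-yl]-5-hydroxy-4-(methoxymethoxy)cyclohex-2-en-1-one | CCCCCCCC/C=C\CCCCCCC[C@]1(O)CC(=O)C=C[C@@H]1OCOC
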